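The route rests on cutting ring A between the quaternary carbon C4 and C5, together with the C9–C10 bond of ring B. This unravels the decalin into an acyclic triene 2-methylacetoacetate. One oxidative radical cascade starts at C4, between the C19 ester and a temporary C3 ketone. It closes rings A and B, sets C4, C5, C9 and C10, and leaves the C8=C17 methylene. It exploits the 1,5-diene pattern C4/C5=C10/C9=C8. The E C5=C10 alkene gives the trans fusion, and the Z C8=C9 alkene (from nerylacetone) gives the axial, 9,10-syn side chain. A phenylmenthyl ester fixes the absolute sense. A temporary 19,6-lactone later brings oxygen to C6β.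

Key step: step 6

Remark on numbering: labdane numbering is used. Ring A is C1–C5 and C10; ring B is C5–C10. C17 is the methylene carbon, C18 the C4 methyl, C19 the C4 carboxyl carbon, C20 the C10 methyl, and C11–C16 the side chain.

Assumption: (−)-8-phenylmenthol is taken to shield the face of the planar C4 radical that leads to the drawn series. If the sense is opposite, the commercial (+)-enantiomer is used in step 4 and nothing else changes.

Step 1
Reactants: 1 nerylacetone [(5Z)-6,10-dimethylundeca-5,9-dien-2-one]; 2 triethyl phosphonoacetate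
Product: 3 ethyl (2E,6Z)-3,7,11-trimethyldodeca-2,6,10-trienoate
Conditions: NaH, THF, 0 °C to rt; chromatography
Reagents that add atoms: none
Why: Horner–Wadsworth–Emmons olefination of a methyl ketone favours the E enoate (long chain trans to the ester), leaves the Z alkene of 1 untouched, and the minor 2Z isomer is removed by chromatography.

Step 2
Reactants: 3 ethyl (2E,6Z)-3,7,11-trimethyldodeca-2,6,10-trienoate
Product: 4 ethyl (2E,6Z,10E)-12-hydroxy-3,7,11-trimethyldodeca-2,6,10-trienoate
Conditions: SeO2 (cat.), t-BuOOH, salicylic acid (cat.), CH2Cl2, 0 °C to rt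
Reagents that add atoms: tert-butyl hydroperoxide, CC(C)(C)OO (oxygen relayed by selenium dioxide, O=[Se]=O)
Why: Selenium dioxide allylic oxidation (ene reaction, then [2,3]-shift) picks the most electron-rich and least hindered terminal isopropylidene group and its E methyl, while the enoate alkene is deactivated.

Step 3
Reactants: 4 ethyl (2E,6Z,10E)-12-hydroxy-3,7,11-trimethyldodeca-2,6,10-trienoate
Product: 5 ethyl (2E,6Z,10E)-12-bromo-3,7,11-trimethyldodeca-2,6,10-trienoate
Conditions: CBr4, PPh3, CH2Cl2, 0 °C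
Reagents that add atoms: tetrabromomethane, BrC(Br)(Br)Br
Why: The Appel reaction converts the primary allylic alcohol to the bromide under neutral conditions, without allylic shift or loss of alkene geometry.

Step 4
Reactants: 6 (−)-8-phenylmenthol [(1R,2S,5R)-5-methyl-2-(2-phenylpropan-2-yl)cyclohexan-1-ol]; 7 ethyl 2-methylacetoacetate
Product: 8 (1R,2S,5R)-8-phenylmenthyl 2-methyl-3-oxobutanoate (both C2 epimers)
Conditions: DMAP (cat.), toluene, reflux, removal of ethanol
Reagents that add atoms: none
Why: DMAP-catalysed transesterification of a β-keto ester is driven by distilling off ethanol and tolerates hindered secondary alcohols; the epimeric α-carbon is irrelevant because it becomes planar in step 6.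

Step 5
Reactants: 8 (1R,2S,5R)-8-phenylmenthyl 2-methyl-3-oxobutanoate; 5 ethyl (2E,6Z,10E)-12-bromo-3,7,11-trimethyldodeca-2,6,10-trienoate
Product: 10 1-ethyl 16-[(1R,2S,5R)-8-phenylmenthyl] (2E,6Z,10E)-3,7,11,15-tetramethyl-14-oxohexadeca-2,6,10-trienedioate, via dilithium dianion 9 (not isolated)
Conditions: LiN(iPr)2 (2.1 equiv), THF, 0 °C; then 5, −78 to 0 °C; aqueous work-up
Reagents that add atoms: none
Why: γ-Alkylation of a β-keto ester dianion works because the more basic terminal carbanion displaces the allylic bromide (SN2) faster than it attacks the hindered β,β-disubstituted enoate, which joins C1 to C2.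

Step 6
Reactants: 10 1-ethyl 16-[(1R,2S,5R)-8-phenylmenthyl] (2E,6Z,10E)-3,7,11,15-tetramethyl-14-oxohexadeca-2,6,10-trienedioate
Product: 11 15-ethyl 19-[(1R,2S,5R)-8-phenylmenthyl] 3-oxo-9βH-labda-8(17),13E-diene-15,19-dioate (5α-H, 10β-methyl, axial 4β-ester, equatorial 4α-methyl, axial 9α side chain)
Conditions: Mn(OAc)3·2H2O (2.2 equiv), Cu(OAc)2·H2O (1 equiv), degassed AcOH, 25 °C, dilute; chromatography
Reagents that add atoms: none
Why: Mn(OAc)3 oxidises the enolised β-keto ester to the electrophilic C4 radical, which adds to C5 of the electron-rich E C5=C10 alkene; the tertiary C10 radical adds to C9 of the Z C8=C9 alkene, and Cu(OAc)2 oxidises the tertiary C8 radical with loss of a C17 hydrogen to the less substituted exocyclic alkene, which is the known manganese triacetate-based oxidative free-radical cyclisation of polyprenyl 2-methylacetoacetates. Ring A closes 6-endo-trig (5-exo would join two fully substituted carbons) and ring B closes 6-endo-trig, both through chair-like transition states. C4 is set by the radical conformer in which the ester lies anti to the C3 carbonyl, so the ester becomes axial and the methyl equatorial; C5 and C10 follow from anti addition across the E alkene (trans fusion); C9 follows from the Z geometry, which places C11 axial and anti to C20. The absolute sense comes from the aryl group of the auxiliary, which covers one face of the planar C4 radical, and the minor diastereomer is removed by chromatography. The cascade must stop after two rings, and the last alkene secures this because it is a β,β-disubstituted enoate: 5-exo attack on it would join two quaternary carbons and 6-endo attack is polarity-mismatched, so oxidation by divalent copper should win.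

Step 7
Reactants: 11 15-ethyl 19-(8-phenylmenthyl) 3-oxo-9βH-labda-8(17),13E-diene-15,19-dioate
Product: 13 15-ethyl 19-[(1R,2S,5R)-8-phenylmenthyl] 9βH-labda-8(17),13E-diene-15,19-dioate, via C3 tosylhydrazone 12 (not isolated)
Conditions: TsNHNH2, EtOH, reflux; evaporate; catecholborane, CHCl3, 0 °C; NaOAc·3H2O, reflux
Reagents that add atoms: none
Why: Tosylhydrazone reduction (a mild variant of the Caglioti reaction) removes the temporary C3 ketone through hydride addition, loss of sulfinate and loss of nitrogen, under conditions that leave esters and both alkenes alone.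

Step 8
Reactants: 13 15-ethyl 19-(8-phenylmenthyl) 9βH-labda-8(17),13E-diene-15,19-dioate
Product: 14 15-ethyl 19-[(1R,2S,5R)-8-phenylmenthyl] 7α-hydroxy-9βH-labda-8(17),13E-diene-15,19-dioate
Conditions: SeO2 (0.5 equiv), t-BuOOH, CH2Cl2, 0 °C to rt
Reagents that add atoms: tert-butyl hydroperoxide, CC(C)(C)OO (oxygen relayed by selenium dioxide, O=[Se]=O)
Why: Selenium dioxide allylic hydroxylation needs an allylic C–H parallel to the π system, which only the axial H7α offers (H9 is equatorial and the enoate is inert), and the [2,3]-shift returns oxygen to the same α face.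

Step 9
Reactants: 14 15-ethyl 19-(8-phenylmenthyl) 7α-hydroxy-9βH-labda-8(17),13E-diene-15,19-dioate
Product: 15 15-ethyl 19-[(1R,2S,5R)-8-phenylmenthyl] 7-oxo-9βH-labda-8(17),13E-diene-15,19-dioate
Conditions: Dess–Martin periodinane, CH2Cl2, 0 °C
Reagents that add atoms: none
Why: Dess–Martin oxidation of the allylic alcohol gives the α-methylene ketone under neutral conditions, which activates C6 as the only enolisable position.

Step 10
Reactants: 15 15-ethyl 19-(8-phenylmenthyl) 7-oxo-9βH-labda-8(17),13E-diene-15,19-dioate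
Product: 16 ethyl 7-oxo-9βH-labda-8(17),13E-dien-19,6β-olid-15-oate (γ-lactone C19(=O)–O–C6β)
Conditions: PhI(OH)OTs (1.2 equiv), MeCN, 40 °C
Reagents that add atoms: [hydroxy(tosyloxy)iodo]benzene, Cc1ccc(cc1)S(=O)(=O)OI(O)c1ccccc1 (its hydroxyl oxygen becomes the lactone carbonyl oxygen)
Why: Proposed new method: acid-catalysed enolisation of the C7 ketone can go only toward C6, the enol attacks trivalent iodine from the open α face, the C19 ester carbonyl held 1,3-diaxial above C6 displaces iodobenzene from the β face and so sets C6–O β, and the water released in the ligand exchange adds to the alkoxy-lactonium ion and expels 8-phenylmenthol; both alkenes are electron-poor and should be inert, C6 cannot epimerise because only the cis-bridged lactone is possible, and the closest known reaction types are the oxylactonisation of 5-oxo carboxylic acids with the same reagent and the ester-assisted closure of 6α-bromo-7-oxo 19-esters of podocarpane diterpenoids to 19,6β-olides.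

Step 11
Reactants: 16 ethyl 7-oxo-9βH-labda-8(17),13E-dien-19,6β-olid-15-oate
Product: 17 ethyl 7α-hydroxy-9βH-labda-8(17),13E-dien-19,6β-olid-15-oate
Conditions: (S)-2-methyl-CBS-oxazaborolidine (0.2 equiv), catecholborane, toluene, −78 °C
Reagents that add atoms: none
Why: Corey–Bakshi–Shibata reduction is 1,2-selective, takes the α-methylene flank as the large group and delivers hydride to the β face, which is also the face left open by the axial C9 side chain, so the 7α (7S) alcohol should form while lactone and enoate survive.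

Step 12
Reactants: 17 ethyl 7α-hydroxy-9βH-labda-8(17),13E-dien-19,6β-olid-15-oate
Product: 18 ethyl 7α-(tert-butyldimethylsilyloxy)-9βH-labda-8(17),13E-dien-19,6β-olid-15-oate
Conditions: TBSOTf, 2,6-lutidine, CH2Cl2, 0 °C
Reagents that add atoms: tert-butyldimethylsilyl triflate, CC(C)(C)[Si](C)(C)OS(=O)(=O)C(F)(F)F
Why: Silylation with the triflate protects the hindered axial allylic alcohol, so that O6 is the only free hydroxyl after the lactone is opened.

Step 13
Reactants: 18 ethyl 7α-(tert-butyldimethylsilyloxy)-9βH-labda-8(17),13E-dien-19,6β-olid-15-oate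
Product: 21 6β-benzoyloxy-7α-(tert-butyldimethylsilyloxy)-9βH-labda-8(17),13E-diene-15,19-dioic acid, via dipotassium hydroxy dicarboxylate 19 (not isolated), via tripotassium alkoxide 20 (not isolated)
Conditions: KOH, EtOH–H2O, reflux; evaporate, azeotrope with toluene; KN(SiMe3)2 (1.1 equiv), THF, −78 °C; BzCl (1.1 equiv), −78 to 0 °C; 1 M HCl to pH 3
Reagents that add atoms: potassium hydroxide, [K+].[OH-]; benzoyl chloride, O=C(Cl)c1ccccc1
Why: Saponification cleaves the temporary lactone and the ethyl ester, the carboxylates cannot re-close while they stay ionised, the potassium alkoxide at O6 is by far the strongest nucleophile toward benzoyl chloride (ester formation by acylation), and the trans-diaxial O6/O7 pair rules out silyl migration.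

Step 14
Reactants: 21 6β-benzoyloxy-7α-(tert-butyldimethylsilyloxy)-9βH-labda-8(17),13E-diene-15,19-dioic acid
Product: 23 6β-benzoyloxy-15-hydroxy-7α-(tert-butyldimethylsilyloxy)-9βH-labda-8(17),13E-dien-19-oic acid, via C15 mixed carbonic anhydride 22 (not isolated)
Conditions: i-BuOCOCl (1.05 equiv), N-methylmorpholine (2.1 equiv), THF, −15 °C; then NaBH4, THF–H2O, 0 °C
Reagents that add atoms: none
Why: In the mixed-anhydride/borohydride reduction of a carboxylic acid, the open conjugated C15 acid is activated and reduced to the allylic alcohol, while the neopentyl axial C19 acid, the benzoate and the alkenes are left alone.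

Step 15
Reactants: 23 6β-benzoyloxy-15-hydroxy-7α-(tert-butyldimethylsilyloxy)-9βH-labda-8(17),13E-dien-19-oic acid
Product: 24 6β-benzoyloxy-7α,15-dihydroxy-9βH-labda-8(17),13E-dien-19-oic acid (CNP0149011.1)
Conditions: HF·pyridine, THF, 0 °C to rt
Reagents that add atoms: none
Why: Fluoride-mediated desilylation frees the 7α-hydroxyl without touching the benzoate, the acid or the allylic alcohols.

Compound list
1 | nerylacetone, (5Z)-6,10-dimethylundeca-5,9-dien-2-one | CC(=O)CC/C=C(/C)CCC=C(C)C | starting material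
2 | triethyl phosphonoacetate | CCOC(=O)CP(=O)(OCC)OCC | starting material
3 | ethyl (2E,6Z)-3,7,11-trimethyldodeca-2,6,10-trienoate | CCOC(=O)/C=C(\C)CC/C=C(/C)CCC=C(C)C | intermediate
4 | ethyl (2E,6Z,10E)-12-hydroxy-3,7,11-trimethyldodeca-2,6,10-trienoate | CCOC(=O)/C=C(\C)CC/C=C(/C)CC/C=C(\C)CO | intermediate
5 | ethyl (2E,6Z,10E)-12-bromo-3,7,11-trimethyldodeca-2,6,10-trienoate | CCOC(=O)/C=C(\C)CC/C=C(/C)CC/C=C(\C)CBr | intermediate
6 | (−)-8-phenylmenthol, (1R,2S,5R) | CC(C)(c1ccccc1)[C@@H]1CC[C@@H](C)C[C@H]1O | starting material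
7 | ethyl 2-methylacetoacetate | CCOC(=O)C(C)C(C)=O | starting material
8 | (1R,2S,5R)-8-phenylmenthyl 2-methyl-3-oxobutanoate (C2 epimers) | CC(=O)C(C)C(=O)O[C@@H]1C[C@H](C)CC[C@H]1C(C)(C)c1ccccc1 | intermediate
9 | dilithium dianion of 8 | [Li+].[Li+].C=C([O-])C(C)=C([O-])O[C@@H]1C[C@H](C)CC[C@H]1C(C)(C)c1ccccc1 | intermediate
10 | 1-ethyl 16-(8-phenylmenthyl) (2E,6Z,10E)-3,7,11,15-tetramethyl-14-oxohexadeca-2,6,10-trienedioate (C15 epimers) | CCOC(=O)/C=C(\C)CC/C=C(/C)CC/C=C(\C)CCC(=O)C(C)C(=O)O[C@@H]1C[C@H](C)CC[C@H]1C(C)(C)c1ccccc1 | intermediate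
11 | 15-ethyl 19-(8-phenylmenthyl) 3-oxo-9βH-labda-8(17),13E-diene-15,19-dioate | C=C1[C@@H](CC/C(C)=C/C(=O)OCC)[C@@]2(C)CCC(=O)[C@](C)(C(=O)O[C@@H]3C[C@H](C)CC[C@H]3C(C)(C)c3ccccc3)[C@@H]2CC1 | intermediate
12 | C3 tosylhydrazone of 11 | C=C1[C@@H](CC/C(C)=C/C(=O)OCC)[C@@]2(C)CCC(=NNS(=O)(=O)c3ccc(C)cc3)[C@](C)(C(=O)O[C@@H]3C[C@H](C)CC[C@H]3C(C)(C)c3ccccc3)[C@@H]2CC1 | intermediate
13 | 15-ethyl 19-(8-phenylmenthyl) 9βH-labda-8(17),13E-diene-15,19-dioate | C=C1[C@@H](CC/C(C)=C/C(=O)OCC)[C@@]2(C)CCC[C@](C)(C(=O)O[C@@H]3C[C@H](C)CC[C@H]3C(C)(C)c3ccccc3)[C@@H]2CC1 | intermediate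
14 | 15-ethyl 19-(8-phenylmenthyl) 7α-hydroxy-9βH-labda-8(17),13E-diene-15,19-dioate | C=C1[C@@H](CC/C(C)=C/C(=O)OCC)[C@@]2(C)CCC[C@](C)(C(=O)O[C@@H]3C[C@H](C)CC[C@H]3C(C)(C)c3ccccc3)[C@@H]2C[C@H]1O | intermediate
15 | 15-ethyl 19-(8-phenylmenthyl) 7-oxo-9βH-labda-8(17),13E-diene-15,19-dioate | C=C1[C@@H](CC/C(C)=C/C(=O)OCC)[C@@]2(C)CCC[C@](C)(C(=O)O[C@@H]3C[C@H](C)CC[C@H]3C(C)(C)c3ccccc3)[C@@H]2CC1=O | intermediate
16 | ethyl 7-oxo-9βH-labda-8(17),13E-dien-19,6β-olid-15-oate | C=C1[C@@H](CC/C(C)=C/C(=O)OCC)[C@@]2(C)CCC[C@](C)(C(=O)O3)[C@@H]2[C@H]3C1=O | intermediate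
17 | ethyl 7α-hydroxy-9βH-labda-8(17),13E-dien-19,6β-olid-15-oate | C=C1[C@@H](CC/C(C)=C/C(=O)OCC)[C@@]2(C)CCC[C@](C)(C(=O)O3)[C@@H]2[C@H]3[C@H]1O | intermediate
18 | ethyl 7α-(tert-butyldimethylsilyloxy)-9βH-labda-8(17),13E-dien-19,6β-olid-15-oate | C=C1[C@@H](CC/C(C)=C/C(=O)OCC)[C@@]2(C)CCC[C@](C)(C(=O)O3)[C@@H]2[C@H]3[C@H]1O[Si](C)(C)C(C)(C)C | intermediate
19 | dipotassium 6β-hydroxy-7α-(tert-butyldimethylsilyloxy)-9βH-labda-8(17),13E-diene-15,19-dioate | [K+].[K+].C=C1[C@@H](CC/C(C)=C/C(=O)[O-])[C@@]2(C)CCC[C@](C)(C(=O)[O-])[C@@H]2[C@H](O)[C@H]1O[Si](C)(C)C(C)(C)C | intermediate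
20 | tripotassium 6β-alkoxide of 19 | [K+].[K+].[K+].C=C1[C@@H](CC/C(C)=C/C(=O)[O-])[C@@]2(C)CCC[C@](C)(C(=O)[O-])[C@@H]2[C@H]([O-])[C@H]1O[Si](C)(C)C(C)(C)C | intermediate
21 | 6β-benzoyloxy-7α-(tert-butyldimethylsilyloxy)-9βH-labda-8(17),13E-diene-15,19-dioic acid | C=C1[C@@H](CC/C(C)=C/C(=O)O)[C@@]2(C)CCC[C@](C)(C(=O)O)[C@@H]2[C@H](OC(=O)c2ccccc2)[C@H]1O[Si](C)(C)C(C)(C)C | intermediate
22 | C15 isobutyl carbonic mixed anhydride of 21 | C=C1[C@@H](CC/C(C)=C/C(=O)OC(=O)OCC(C)C)[C@@]2(C)CCC[C@](C)(C(=O)O)[C@@H]2[C@H](OC(=O)c2ccccc2)[C@H]1O[Si](C)(C)C(C)(C)C | intermediate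
23 | 6β-benzoyloxy-15-hydroxy-7α-(tert-butyldimethylsilyloxy)-9βH-labda-8(17),13E-dien-19-oic acid | C=C1[C@@H](CC/C(C)=C/CO)[C@@]2(C)CCC[C@](C)(C(=O)O)[C@@H]2[C@H](OC(=O)c2ccccc2)[C@H]1O[Si](C)(C)C(C)(C)C | intermediate
24 | 6β-benzoyloxy-7α,15-dihydroxy-9βH-labda-8(17),13E-dien-19-oic acid (CNP0149011.1) | C=C1[C@@H](CC/C(C)=C/CO)[C@@]2(C)CCC[C@](C)(C(=O)O)[C@@H]2[C@H](OC(=O)c2ccccc2)[C@H]1O | target

Total step count: 15. Longest linear sequence: 14 steps (steps 1–3 and 5–15, from nerylacetone).

Steps most likely to fail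

1. Step 10 (proposed new method). External tosylate may capture the C6 iodane before the ester carbonyl does. The iodane may also oxidise elsewhere, so that α-tosyloxylation competes with lactone closure. The fallback separates activation from closure; it sets out from 15 and comes back at 16. α′-Bromination of 15 with PhNMe3Br3 in THF at 0 °C should give the 15-ethyl 19-(8-phenylmenthyl) 6α-bromo-7-oxo diester F1, because both alkenes are electron-poor. AgOTf in wet acetone then abstracts bromide behind a non-nucleophilic counter-ion. The C19 ester carbonyl attacks C6 from the β face, and water releases 8-phenylmenthol to give 16. This is the classical halide route to 19,6β-olides.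

2. Step 6 (key step). Facial selectivity of the auxiliary may be poor. The chair preference for the Z alkene may erode, giving the C9 epimer. A third ring closure may compete with copper-mediated oxidation. The fallback replaces the metal oxidants by a group-transfer chain and a separate alkene-forming event; it sets out from 10 and comes back at 11. Selenenylation of 10 (NaH, PhSeCl, THF) gives the α-phenylselanyl β-keto diester F2. Photolysis at low temperature in benzene–hexane should carry the same two ring closures by phenylselanyl group transfer, giving the bicyclic C8 phenylselenide F3. Fast selenium transfer cuts off further cyclisation. Oxidation with H2O2 and syn elimination of the selenoxide toward the C17 methyl gives 11.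

3. Step 13. The hindered lactone may open incompletely. The C19 carboxylate may be acylated instead of O6, in which case the mixed anhydride collapses back to the lactone. The fallback masks the carboxyl groups as esters before acylation; it sets out from 18 (through 19) and comes back at 21. The dry dipotassium salt 19 is alkylated with allyl bromide in DMF to the bis(allyl) 6β-hydroxy diester F4. This is benzoylated at once (BzCl, DMAP, pyridine, 0 °C) to the bis(allyl) 6β-benzoate F5. Pd(PPh3)4 (zerovalent palladium) with morpholine removes both allyl groups and returns 21.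

Further compounds
F1 | step 10 | 15-ethyl 19-(8-phenylmenthyl) 6α-bromo-7-oxo-9βH-labda-8(17),13E-diene-15,19-dioate | C=C1[C@@H](CC/C(C)=C/C(=O)OCC)[C@@]2(C)CCC[C@](C)(C(=O)O[C@@H]3C[C@H](C)CC[C@H]3C(C)(C)c3ccccc3)[C@@H]2[C@@H](Br)C1=O
F2 | step 6 | 1-ethyl 16-(8-phenylmenthyl) (2E,6Z,10E)-3,7,11,15-tetramethyl-14-oxo-15-(phenylselanyl)hexadeca-2,6,10-trienedioate | CCOC(=O)/C=C(\C)CC/C=C(/C)CC/C=C(\C)CCC(=O)C(C)([Se]c1ccccc1)C(=O)O[C@@H]1C[C@H](C)CC[C@H]1C(C)(C)c1ccccc1
F3 | step 6 | 15-ethyl 19-(8-phenylmenthyl) 3-oxo-8-(phenylselanyl)-9βH-labd-13E-ene-15,19-dioate (C8 epimers) | CC1([Se]c2ccccc2)[C@@H](CC/C(C)=C/C(=O)OCC)[C@@]2(C)CCC(=O)[C@](C)(C(=O)O[C@@H]3C[C@H](C)CC[C@H]3C(C)(C)c3ccccc3)[C@@H]2CC1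
F4 | step 13 | diallyl 6β-hydroxy-7α-(tert-butyldimethylsilyloxy)-9βH-labda-8(17),13E-diene-15,19-dioate | C=C1[C@@H](CC/C(C)=C/C(=O)OCC=C)[C@@]2(C)CCC[C@](C)(C(=O)OCC=C)[C@@H]2[C@H](O)[C@H]1O[Si](C)(C)C(C)(C)C
F5 | step 13 | diallyl 6β-benzoyloxy-7α-(tert-butyldimethylsilyloxy)-9βH-labda-8(17),13E-diene-15,19-dioate | C=C1[C@@H](CC/C(C)=C/C(=O)OCC=C)[C@@]2(C)CCC[C@](C)(C(=O)OCC=C)[C@@H]2[C@H](OC(=O)c2ccccc2)[C@H]1O[Si](C)(C)C(C)(C)C
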